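The ether oxygen ties C3' to C8. C3' is the carbinol carbon of ring D (the methylidenecyclohexane), where the C–O bond is axial. C8 is an equatorial site of ring B next to spiro carbon C7. The resulting oxolane (ring C) is trans-fused to ring B and forms the two-atom bridge of a 6-oxabicyclo[3.2.1]octane on ring D.
Last cut, O–C8: a fluoride-triggered, inverting Williamson closure of the C3' silyl ether / axial C8 mesylate 26. Compound 26 comes from spiro ketone 24 by equatorial hydride delivery and mesylation.
Ring D: the C7–C6' bond is made by intramolecular palladium-catalysed enolate alkenylation (new bond axial, CMe2 branch equatorial). The side chain comes from a ketal Claisen rearrangement with prenol (C7–CMe2), ozonolysis and a catalytic enantioselective alkylzinc addition (sets C3').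
Ring A functions: C4 ketone + MeMgBr gives the axial OH. C1 ketone → bromoalkene → hydrogen-atom-transfer hydrogenation gives the equatorial Br.
Rings A/B: enantioselective Diels–Alder reaction of quinone 3 (ring A) with silyloxydiene 2 (closes ring B), then cis→trans epimerisation. Order of rings: A (from 3), B, D, C.

Key step: step 19

Locants: the decalin is numbered C1 (CHBr), C2, C3, C4 (carbinol carbon), C5 (ring-fusion CH), C6, C7 (spiro carbon), C8 (ether carbon), C9, C10 (ring-fusion carbon bearing CH3). Ring D is C7, C2' (CMe2), C3' (carbinol carbon), C4', C5', C6' (methylidene carbon). "syn" and "anti" refer to the face of the C10 methyl group. Absolute configuration is as in the SMILES.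

Assumption: the BINOL antipode written in step 2 is taken to shield the quinone face that leads to 4. The sense of induction has to be checked on 4, and the other antipode is equally available.

Step 1
Reactants: 1 but-3-en-2-one
Product: 2 2-(tert-butyldimethylsilyloxy)buta-1,3-diene
Conditions: TBSOTf, Et3N, Et2O, 0 °C
Reagents that add atoms: tert-butyldimethylsilyl triflate, CC(C)(C)[Si](C)(C)OS(=O)(=O)C(F)(F)F
Why: Soft enolisation and O-silylation of the methyl ketone gives the 2-silyloxydiene, whose robust silyl enol ether later masks C8 through steps 3 to 5; no stereocentre is formed.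

Step 2
Reactants: 2 2-(tert-butyldimethylsilyloxy)buta-1,3-diene; 3 2-methoxy-5-methyl-1,4-benzoquinone
Product: 4 cis-fused adduct (Δ2,Δ7-octalin-1,4-dione; 3-OMe; 8-OTBS; 10-CH3; C5–H syn)
Conditions: (R)-BINOL/TiCl2(Oi-Pr)2 (20 mol %), toluene, −40 → 0 °C
Reagents that add atoms: none
Why: In this chiral-Lewis-acid-catalysed quinone Diels–Alder reaction the methoxy group switches off its own C=C and, chelated to titanium together with the adjacent C=O, makes the methyl-bearing carbon the acceptor for the nucleophilic CH2 terminus of 2 (oxygen ends at C8), suprafacial addition gives the cis fusion, and the ligand selects the quinone face, which sets C10 and C5.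

Step 3
Reactants: 4 cis-fused adduct
Product: 5 trans-fused enedione (C5–H anti)
Conditions: DBU (0.2 equiv), CH2Cl2, 23 °C
Reagents that add atoms: none
Why: Thermodynamic epimerisation through the C4 enolate, known for angularly methylated quinone adducts, inverts C5 because sp2 C4 and C8 spare the axial methyl two of its syn-axial contacts in the trans isomer, while quaternary C10 cannot change.

Step 4
Reactants: 5 trans-fused enedione
Product: 7 trans-Δ7-octalin-1,4-dione (8-OTBS; 10-CH3), via methoxy dione 6 (not isolated)
Conditions: SmI2 (4.5 equiv), THF–MeOH, −78 → 0 °C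
Reagents that add atoms: none
Why: Samarium diiodide first saturates the enedione C2=C3 (conjugate reduction) and then cleaves the C3–OMe bond next to the C4 ketone (reductive removal of an α-alkoxy group), touching neither the silyl enol ether nor C5 or C10.

Step 5
Reactants: 7 trans-Δ7-octalin-1,4-dione
Product: 8 C4 tertiary alcohol (C4–CH3 equatorial; C4–OH axial and syn; C1 ketone kept)
Conditions: MeMgBr (1.1 equiv), CeCl3·2LiCl, THF, −78 °C
Reagents that add atoms: methylmagnesium bromide, C[Mg]Br
Why: The cerium-assisted Grignard 1,2-addition picks C4 because C1 is neopentyl, and it enters equatorially because the 1,3-diaxial C10 methyl closes the axial path, which sets C4 and at the same time locks C5.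

Step 6
Reactants: 8 C4 tertiary alcohol
Product: 9 C8 dimethyl ketal of the C1-keto C4-alcohol
Conditions: MeOH, HC(OMe)3, CSA (5 mol %), 0 → 23 °C
Reagents that add atoms: methanol, CO
Why: Acid methanolysis of the silyl enol ether (protonation at C7, then ketalisation of the oxocarbenium ion) masks C8 against steps 8 to 10, the hindered C1 ketone does not ketalise, and no stereocentre changes.

Step 7
Reactants: 9 C8 dimethyl ketal
Product: 10 C4 triethylsilyl ether
Conditions: TESOTf, 2,6-lutidine, CH2Cl2, −40 → 0 °C
Reagents that add atoms: triethylsilyl triflate, CC[Si](CC)(CC)OS(=O)(=O)C(F)(F)F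
Why: Silyl triflate silylation covers the hindered tertiary alcohol for the enolate and sulfonylation steps, and the group falls off with fluoride in step 19.

Step 8
Reactants: 10 C4 triethylsilyl ether
Product: 11 C1 hydrazone
Conditions: N2H4·H2O, Et3N, EtOH, 80 °C
Reagents that add atoms: hydrazine, NN
Why: Hydrazone condensation occurs at the only free carbonyl group, and the ketal and silyl ether are stable to the basic medium.

Step 9
Reactants: 11 C1 hydrazone
Product: 12 C1 bromoalkene (C1(Br)=C2)
Conditions: NBS (2.2 equiv), pyridine, CH2Cl2, −10 °C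
Reagents that add atoms: N-bromosuccinimide, O=C1CCC(=O)N1Br
Why: In the Barton vinyl halide synthesis, oxidation to the diazoalkane, bromination, loss of N2 and loss of a C2 proton (C10 carries none) give the bromoalkene, as known for neopentyl ketone hydrazones.

Step 10
Reactants: 12 C1 bromoalkene
Product: 13 equatorial C1 bromide (Br syn; C8 ketal; C4 OTES)
Conditions: Mn(dpm)3 (10 mol %), PhSiH3, t-BuOOH, i-PrOH, 23 °C, Ar
Reagents that add atoms: none
Why: Metal-hydride hydrogen-atom-transfer hydrogenation, which keeps the C–halogen bond of haloalkenes, adds H to C2, and the C1 α-bromo radical then takes its H on the axial face anti to the C10 methyl, giving the thermodynamically preferred equatorial bromide.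

Step 11
Reactants: 13 equatorial C1 bromide; 14 3-methylbut-2-en-1-ol
Product: 17 C8 ketone with equatorial C7 1,1-dimethylallyl group (C7–H axial and anti), via prenyl enol ether 15 (not isolated), via axial ketone epimer 16 (not isolated)
Conditions: 14 (10 equiv), EtCO2H (10 mol %), xylene, 140 °C, MeOH distilled off; then DBU (cat.), 23 °C
Reagents that add atoms: none
Why: In the ketal Claisen rearrangement, alcohol exchange and loss of methanol give the allyl vinyl ether towards C7 (C9 is neopentyl), the [3,3] shift makes the crowded C7–CMe2 bond on the axial face, and enolisation then moves the tertiary alkyl group into the equatorial position.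

Step 12
Reactants: 17 C8 ketone with equatorial C7 1,1-dimethylallyl group
Product: 18 keto aldehyde (C7–CMe2–CHO)
Conditions: O3, CH2Cl2, −78 °C; Me2S
Reagents that add atoms: ozone, [O-][O+]=O
Why: Ozonolysis with reductive work-up cleaves the only alkene to a non-enolisable aldehyde that becomes C3'.

Step 13
Reactants: 19 3-bromobut-3-en-1-ol
Product: 20 2-bromo-4-iodobut-1-ene
Conditions: I2, PPh3, imidazole, CH2Cl2, 0 °C
Reagents that add atoms: iodine, II
Why: Appel-type iodination of the primary alcohol leaves the bromoalkene intact.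

Step 14
Reactants: 18 keto aldehyde; 20 2-bromo-4-iodobut-1-ene
Product: 22 (S)-C3' carbinol with 3-bromobut-3-enyl chain, via bis(3-bromobut-3-enyl)zinc 21 (not isolated)
Conditions: 20, Et2Zn, CuI (0.3 mol %), 50 °C, then vacuum; Ti(Oi-Pr)4, (1R,2R)-C6H10(NHSO2CF3)2 (8 mol %), toluene, −20 °C; 18
Reagents that add atoms: none
Why: Iodine–zinc exchange followed by titanium–bis(sulfonamide)-catalysed enantioselective dialkylzinc addition attacks only the aldehyde, and the (1R,2R) ligand directs the alkyl group to the Si face, which sets (S) at C3' under catalyst control.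

Step 15
Reactants: 22 (S)-C3' carbinol
Product: 23 C3' tert-butyldimethylsilyl ether
Conditions: TBSOTf, 2,6-lutidine, CH2Cl2, 0 °C
Reagents that add atoms: tert-butyldimethylsilyl triflate, CC(C)(C)[Si](C)(C)OS(=O)(=O)C(F)(F)F
Why: Silyl triflate silylation of the neopentyl secondary hydroxyl drains any ring–chain tautomerism of the γ-hydroxy ketone and installs the fluoride-labile mask needed in step 19.

Step 16
Reactants: 23 C3' tert-butyldimethylsilyl ether
Product: 24 spiro ketone (C6' axial and anti on ring B; C2' equatorial; exocyclic CH2 on C6')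
Conditions: Pd(PPh3)4 (10 mol %), KOt-Bu (1.5 equiv), THF–t-BuOH, 23 → 60 °C
Reagents that add atoms: none
Why: In this intramolecular palladium-catalysed α-alkenylation the bromoalkene adds oxidatively to zerovalent palladium, among the equilibrating enolates only the C7 one can close a six-membered ring (the C9 one would need eight, a Curtin–Hammett situation), and the C–C bond forms on the axial face anti to the C10 methyl, which sets C7.

Step 17
Reactants: 24 spiro ketone
Product: 25 axial C8 alcohol (OH syn)
Conditions: LiBH(s-Bu)3 (3 equiv), THF, −78 → 23 °C; aq. NH4Cl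
Reagents that add atoms: none
Why: The bulky borohydride enters equatorially because the 1,3-diaxial C10 methyl closes the axial path, so C8 receives the axial hydroxyl.

Step 18
Reactants: 25 axial C8 alcohol
Product: 26 spiro silyl ether mesylate (C3' OTBS; axial C8 OMs; C4 OTES)
Conditions: MsCl, Et3N, DMAP (cat.), CH2Cl2, 0 °C
Reagents that add atoms: methanesulfonyl chloride, CS(=O)(=O)Cl
Why: Mesylation of the only free hydroxyl proceeds with retention at C8, and the small sulfonylating agent tolerates the crowded axial site.

Step 19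
Reactants: 26 spiro silyl ether mesylate
Product: 28 target compound CNP0412361.2, via diol mesylate 27 (not isolated)
Conditions: Bu4NF (5 equiv), THF, 23 → 60 °C
Reagents that add atoms: none
Why: Fluoride cleaves both silyl ethers, and the C3' alkoxide of 27, brought next to C8 when ring D flips to the chair with O–C3' and C7–C8 1,3-diaxial, attacks C8 opposite the axial mesylate and expels it in one SN2 event. The closest known reaction type is the intramolecular Williamson etherification of a γ-hydroxy secondary sulfonate with inversion. The oxolane (ring C) closes 5-exo-tet, and because the new O–C8 bond spans C3' and C7 of ring D, the same event completes the 6-oxabicyclo[3.2.1]octane. The only stereocentre made, C8, is set by Walden inversion of the axial mesylate fixed in step 17, so the new C–O bond is equatorial and the oxolane is trans-fused. Substitution has to beat E2 loss of the mesylate with the anti-periplanar axial C9–H, the 1,2-shift of the anti-periplanar C6' carbon and any reaction at C1–Br; the proximity of the alkoxide (gem-dimethyl compression, five-membered transition state) and a basic, non-ionising medium favour substitution, the equatorial neopentyl bromide has neither an open rear side nor an anti-periplanar hydrogen, and the C4 alkoxide reaches no electrophile. The attack angle is somewhat bent because C8 is held in ring B, which is why the main risk of the route sits here.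

Compound list
1 | but-3-en-2-one | C=CC(C)=O | starting material
2 | 2-(tert-butyldimethylsilyloxy)buta-1,3-diene | C=CC(=C)O[Si](C)(C)C(C)(C)C | intermediate
3 | 2-methoxy-5-methyl-1,4-benzoquinone | COC1=CC(=O)C(C)=CC1=O | starting material
4 | cis-fused Diels–Alder adduct | CC(C)(C)[Si](C)(C)OC=1C[C@]2(C)C(=O)C=C(OC)C(=O)[C@@H]2CC=1 | intermediate
5 | trans-fused enedione | CC(C)(C)[Si](C)(C)OC=1C[C@]2(C)C(=O)C=C(OC)C(=O)[C@H]2CC=1 | intermediate
6 | 3-methoxy-1,4-dione (either C3 epimer, not isolated) | CC(C)(C)[Si](C)(C)OC=1C[C@]2(C)C(=O)CC(OC)C(=O)[C@H]2CC=1 | intermediate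
7 | trans-Δ7-octalin-1,4-dione silyl enol ether | CC(C)(C)[Si](C)(C)OC=1C[C@]2(C)C(=O)CCC(=O)[C@H]2CC=1 | intermediate
8 | C4 tertiary alcohol | CC(C)(C)[Si](C)(C)OC=1C[C@]2(C)C(=O)CC[C@@](C)(O)[C@H]2CC=1 | intermediate
9 | C8 dimethyl ketal | COC1(OC)C[C@]2(C)C(=O)CC[C@@](C)(O)[C@H]2CC1 | intermediate
10 | C4 triethylsilyl ether | COC1(OC)C[C@]2(C)C(=O)CC[C@@](C)(O[Si](CC)(CC)CC)[C@H]2CC1 | intermediate
11 | C1 hydrazone | COC1(OC)C[C@]2(C)C(=NN)CC[C@@](C)(O[Si](CC)(CC)CC)[C@H]2CC1 | intermediate
12 | C1 bromoalkene | COC1(OC)C[C@]2(C)C(Br)=CC[C@@](C)(O[Si](CC)(CC)CC)[C@H]2CC1 | intermediate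
13 | equatorial C1 bromide | COC1(OC)C[C@]2(C)[C@@H](Br)CC[C@@](C)(O[Si](CC)(CC)CC)[C@H]2CC1 | intermediate
14 | 3-methylbut-2-en-1-ol | CC(C)=CCO | starting material
15 | prenyl enol ether (not isolated) | CC(C)=CCOC=1C[C@]2(C)[C@@H](Br)CC[C@@](C)(O[Si](CC)(CC)CC)[C@H]2CC=1 | intermediate
16 | axial ketone epimer (not isolated) | C=CC(C)(C)[C@@H]1C(=O)C[C@]2(C)[C@@H](Br)CC[C@@](C)(O[Si](CC)(CC)CC)[C@H]2C1 | intermediate
17 | C8 ketone with equatorial C7 1,1-dimethylallyl group | C=CC(C)(C)[C@H]1C(=O)C[C@]2(C)[C@@H](Br)CC[C@@](C)(O[Si](CC)(CC)CC)[C@H]2C1 | intermediate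
18 | keto aldehyde | O=CC(C)(C)[C@H]1C(=O)C[C@]2(C)[C@@H](Br)CC[C@@](C)(O[Si](CC)(CC)CC)[C@H]2C1 | intermediate
19 | 3-bromobut-3-en-1-ol | C=C(Br)CCO | starting material
20 | 2-bromo-4-iodobut-1-ene | C=C(Br)CCI | intermediate
21 | bis(3-bromobut-3-enyl)zinc (not isolated) | C=C(Br)CC[Zn]CCC(Br)=C | intermediate
22 | (S)-C3' carbinol | C=C(Br)CC[C@H](O)C(C)(C)[C@H]1C(=O)C[C@]2(C)[C@@H](Br)CC[C@@](C)(O[Si](CC)(CC)CC)[C@H]2C1 | intermediate
23 | C3' tert-butyldimethylsilyl ether | C=C(Br)CC[C@H](O[Si](C)(C)C(C)(C)C)C(C)(C)[C@H]1C(=O)C[C@]2(C)[C@@H](Br)CC[C@@](C)(O[Si](CC)(CC)CC)[C@H]2C1 | intermediate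
24 | spiro ketone | C=C1CC[C@H](O[Si](C)(C)C(C)(C)C)C(C)(C)[C@]12C(=O)C[C@]3(C)[C@@H](Br)CC[C@@](C)(O[Si](CC)(CC)CC)[C@H]3C2 | intermediate
25 | axial C8 alcohol | C=C1CC[C@H](O[Si](C)(C)C(C)(C)C)C(C)(C)[C@]12[C@@H](O)C[C@]3(C)[C@@H](Br)CC[C@@](C)(O[Si](CC)(CC)CC)[C@H]3C2 | intermediate
26 | spiro silyl ether mesylate (key-step precursor, C4 hydroxyl carried as TES ether) | C=C1CC[C@H](O[Si](C)(C)C(C)(C)C)C(C)(C)[C@]12[C@@H](OS(C)(=O)=O)C[C@]3(C)[C@@H](Br)CC[C@@](C)(O[Si](CC)(CC)CC)[C@H]3C2 | intermediate
27 | diol mesylate (reacts as its C3' alkoxide, not isolated) | C=C1CC[C@H](O)C(C)(C)[C@]12[C@@H](OS(C)(=O)=O)C[C@]3(C)[C@@H](Br)CC[C@@](C)(O)[C@H]3C2 | intermediate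
28 | CNP0412361.2 (1S,4R,5S,7R,8R,10S,3'S in the locants used here) | C=C1CC[C@@H]2O[C@@H]3C[C@]4(C)[C@@H](Br)CC[C@@](C)(O)[C@H]4C[C@]13C2(C)C | target

Total step count: 19
Longest linear sequence: 18 steps (steps 1 to 12 and 14 to 19)

Steps most likely to fail

Step 19. Anti-periplanar E2 loss of the axial mesylate, or migration of the alkenyl carbon from C7 to C8, may outrun substitution. The reason is that the tethered alkoxide reaches the rear of C8 only at a bent angle.

The fallback exchanges the roles of the two carbons and forms O–C3' instead. It sets out from 18 and comes back at 28. Aldehyde 18 is alkylated as in step 14, but with the (1S,2S) ligand, to give the C3'-epimeric (R)-carbinol F1. Silylation as in step 15 gives the (R)-carbinol TBS ether F2, and the palladium closure of step 16 gives the C3'-epimeric spiro ketone F3. Bu4NF frees the keto diol F4, whose C3' hydroxyl lies anti to C8 on ring D and cannot form a hemiketal. MsCl/Et3N then sulfonylates its only secondary hydroxyl to the keto C3' mesylate F5. Equilibrating Meerwein–Ponndorf–Verley reduction with Al(Oi-Pr)3 in i-PrOH–toluene at 100 °C gives the more stable equatorial C8 carbinol C3' mesylate F6. With KH in THF, the alkoxide on C8 (axial on ring D) displaces the equatorial ring-D mesylate from its rear. This 1,3-bridging SN2 has a collinear trajectory, inverts C3' to (S) and gives 28.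

Step 16. Carbon–carbon reductive elimination at C7, which creates two adjacent quaternary carbons, may be too slow. Base-induced dehydrobromination of the bromoalkene or simple protodehalogenation could then take over.

The fallback replaces enolate coupling by a neutral intramolecular Heck reaction on a regiodefined cyclic enol ether. It sets out from 22 and comes back at 24. Carbinol 22 is dehydrated (PPTS, toluene, reflux) to the tetrasubstituted dihydrofuran F7, in which C8=C7 is the only possible nucleophilic alkene. Pd(OAc)2, PPh3 and Ag2CO3 in MeCN at 80 °C then effect 6-exo-trig carbopalladation at C7 on the face fixed by C3'. Syn β-hydride loss towards C9 gives the bridged dienyl ether F8. Aqueous oxalic acid in THF hydrolyses the enol ether to the spiro hydroxy ketone F9, and TBSOTf/2,6-lutidine converts it into 24.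

Step 11. Three things may go wrong at 140 °C. The strained ketal may collapse to the methyl enol ether or the ketone without exchanging with prenol. Prenol may ionise under acid. The tertiary silyl ether may be lost.

The fallback builds the same C7 branch by aldol condensation and conjugate addition. It sets out from 13 and comes back at 17. PPTS in wet acetone hydrolyses 13 to the C8 ketone F10. LDA (deprotonation at C7, since C9 is neopentyl) and then acetone give the acetone aldol F11. MsCl/Et3N followed by DBU gives the isopropylidene ketone F12. Copper-catalysed conjugate addition of CH2=CHMgBr (CuBr·SMe2, TMSCl, THF, −78 °C), with acidic work-up and DBU equilibration, delivers 17.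

Further compounds
F1 | step 19 | C3'-epimeric (R)-carbinol | C=C(Br)CC[C@@H](O)C(C)(C)[C@H]1C(=O)C[C@]2(C)[C@@H](Br)CC[C@@](C)(O[Si](CC)(CC)CC)[C@H]2C1
F2 | step 19 | (R)-carbinol TBS ether | C=C(Br)CC[C@@H](O[Si](C)(C)C(C)(C)C)C(C)(C)[C@H]1C(=O)C[C@]2(C)[C@@H](Br)CC[C@@](C)(O[Si](CC)(CC)CC)[C@H]2C1
F3 | step 19 | C3'-epimeric spiro ketone | C=C1CC[C@@H](O[Si](C)(C)C(C)(C)C)C(C)(C)[C@]12C(=O)C[C@]3(C)[C@@H](Br)CC[C@@](C)(O[Si](CC)(CC)CC)[C@H]3C2
F4 | step 19 | keto diol | C=C1CC[C@@H](O)C(C)(C)[C@]12C(=O)C[C@]3(C)[C@@H](Br)CC[C@@](C)(O)[C@H]3C2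
F5 | step 19 | keto C3' mesylate | C=C1CC[C@@H](OS(C)(=O)=O)C(C)(C)[C@]12C(=O)C[C@]3(C)[C@@H](Br)CC[C@@](C)(O)[C@H]3C2
F6 | step 19 | equatorial C8 carbinol C3' mesylate | C=C1CC[C@@H](OS(C)(=O)=O)C(C)(C)[C@]12[C@H](O)C[C@]3(C)[C@@H](Br)CC[C@@](C)(O)[C@H]3C2
F7 | step 16 | tetrasubstituted dihydrofuran | C=C(Br)CC[C@@H]1OC=2C[C@]3(C)[C@@H](Br)CC[C@@](C)(O[Si](CC)(CC)CC)[C@H]3CC=2C1(C)C
F8 | step 16 | bridged dienyl ether | C=C1CC[C@@H]2OC3=C[C@]4(C)[C@@H](Br)CC[C@@](C)(O[Si](CC)(CC)CC)[C@H]4C[C@]13C2(C)C
F9 | step 16 | spiro hydroxy ketone | C=C1CC[C@H](O)C(C)(C)[C@]12C(=O)C[C@]3(C)[C@@H](Br)CC[C@@](C)(O[Si](CC)(CC)CC)[C@H]3C2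
F10 | step 11 | C8 ketone | O=C1C[C@]2(C)[C@@H](Br)CC[C@@](C)(O[Si](CC)(CC)CC)[C@H]2CC1
F11 | step 11 | acetone aldol | CC(C)(O)[C@H]1C(=O)C[C@]2(C)[C@@H](Br)CC[C@@](C)(O[Si](CC)(CC)CC)[C@H]2C1
F12 | step 11 | isopropylidene ketone | CC(C)=C1C(=O)C[C@]2(C)[C@@H](Br)CC[C@@](C)(O[Si](CC)(CC)CC)[C@H]2C1
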